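(The readings were generated by integration on assumed constants, and the scatter is random.)

Side product is bought with incoming ligand: a starting complex takes up one and the leaving ligand it frees is taken back, so each side product counts one ligand spent. In this flask, starting complex exchanges stepwise and reversibly up to complex with three exchanged, each exchange freeing leaving ligand. Leaving ligand plus complex with one exchanged gives side product, and protic impurity turns starting complex into quenched substrate.

| flask | starting complex | incoming ligand | protic impurity | remark | time |
|---|---|---|---|---|---|
| green | 0.050 M (in portions, 4) | 0.125 M | 1 mM | the very flask that is asked about, followed so far; portions every 50 s |  |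
| flask | 0.050 M (in portions, 4) | 0.125 M | 1.00 mM | the portions of starting complex follow each other after 50 s, the first at the start | 15 min |
green run (percent of the starting complex charged)

| time / min | starting complex / % | complex with one exchanged / % | side product / % |
|---|---|---|---|
| 0.833 | 7.3 | 6.4 | 0.6 |
| 1.50 | 15.8 | 12.3 | 3.4 |
| 2.50 | 25.6 | 18.0 | 9.9 |
| 3.00 | 38.7 | 21.7 | 16.5 |
| 4.00 | 30.7 | 17.5 | 28.8 |
| 5.00 | 25.3 | 15.6 | 36.2 |
| 6.00 | 21.3 | 12.4 | 42.7 |

(scatter of a reading: 0.5 percentage points)
- conversion of starting complex at 15 min
- amount of complex with one exchanged at 15 min, in percent of the starting complex charged
- amount of side product at 15 min, in percent of the starting complex charged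
- what may be going on: starting complex + incoming ligand <-> leaving ligand + complex with one exchanged; complex with one exchanged + incoming ligand <-> leaving ligand + complex with two exchanged; complex with two exchanged + incoming ligand <-> leaving ligand + complex with three exchanged; leaving ligand + complex with one exchanged -> side product; protic impurity + starting complex -> quenched substrate

1. This flask holds 2.50 incoming ligand per complex charged. The impurity can claim 2.00 % of the charge, so side product has a ceiling of 98.0 %.

2. The side-product curve starts nearly flat, at 0.6 % after 0.833 min. Once the last portion is in, at 2.50 min, it climbs by 0.123 min⁻¹ of the charge. It crosses starting complex near 4.15 min, then bends to a read slope of 0.0650 min⁻¹.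

3. Complexes unread at 6.00 min amount to 21.6 %. Counting them as complex with three exchanged, ligand spent per complex charged is at most 1.20: this is the turnover count, side product plus complex with one exchanged plus 2 and 3 times the higher complexes.

4. If the whole remainder ended as complex with three exchanged, the count would reach 2.09, so in this flask the supply of incoming ligand holds.

5. I hold the unread complexes fixed and drain starting complex and complex with one exchanged as a pseudo-first-order feed at the read slope. That puts side product at 70.5 %.

The forecast says conversion 93 %, complex with one exchanged 5 %, side product 70 %, and differs from me in its ground: “The pool should then shrink slowly through reversal”.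

The flask gives conversion 95.0 %, complex with one exchanged 3.60 % and side product 71.2 %, each within the tolerance of the forecast.

    starting complex + incoming ligand ⇌ leaving ligand + complex with one exchanged (K = 0.400, k = 0.225 L mol⁻¹ s⁻¹)
    complex with one exchanged + incoming ligand ⇌ leaving ligand + complex with two exchanged (K = 0.190, k = 1.00 L mol⁻¹ s⁻¹)
    complex with two exchanged + incoming ligand ⇌ leaving ligand + complex with three exchanged (K = 3.37, k = 0.120 L mol⁻¹ s⁻¹)
    leaving ligand + complex with one exchanged → side product (k = 0.240 L mol⁻¹ s⁻¹)
    protic impurity + starting complex → quenched substrate (k = 1.40 L mol⁻¹ s⁻¹)

At 15 min this flask is not at rest. Its 49 % of incoming ligand left means 1.28 turnovers, against 1.20 at the last reading. The neighbour with 0.075 M of incoming ligand holds 1.50 per complex, keeps 33 % and has spent 1.01, with 62.2 % side product. Left until 150 min, this flask's complex with three exchanged falls from 16.7 % to 6.07 % and side product reaches 91.5 %. Its count falls back to 1.10 ligand per complex charged, still above the 0.980 per complex charged of a charge wholly side product.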